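The cyclohexane is disconnected by a retro-[4+2] across C1–C2 and C5–C6 (ring atoms: C1 carbinol, C3 CHCl, C4 CBrMe). The C3–C4 bromochloride is a masked isoprene alkene. The oxygenated quaternary C1, para to the methyl-bearing C4, is the α-carbon of a 2-acyloxyacrolein. One catalytic enantioselective Diels–Alder reaction of isoprene with this enal thus closes the carbocycle and sets C1. Because the C1 oxygen is cis to the C4 bromine, it then relays C1 to C3 and C4 through a transient 7-oxa bridge (chloroetherification, then bromide opening with retention). Aldol extension and methylenation complete the side chain.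

Key step: step 3

Remark 1: the target is read as (1R,3S,4S)-4-bromo-3-chloro-1-[(4S)-4-hydroxy-6-methylhepta-1,5-dien-2-yl]-4-methylcyclohexan-1-ol, with C1–OH cis to C4–Br and trans to C3–Cl.
Remark 2: the antipodes of the diamine catalyst (step 3) and of Ipc2BCl (step 8) are assigned by analogy with related substrates; both antipodes of each are commercial, and the other is used if the sense of induction proves opposite.

Step 1
Reactants: 1 2,2-dimethyl-1,3-dioxan-5-one; 2 cyclohexanecarbonyl chloride
Product: 4 2,2-dimethyl-4H-1,3-dioxin-5-yl cyclohexanecarboxylate, via potassium enolate 3 (not isolated)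
Conditions: KHMDS, THF, −78 °C; then 2, −78 → 0 °C
Reagents that add atoms: none
Why: O-acylation of a potassium ketone enolate with an acyl chloride should give the enol ester.

Step 2
Reactants: 4 2,2-dimethyl-4H-1,3-dioxin-5-yl cyclohexanecarboxylate
Product: 5 3-oxoprop-1-en-2-yl cyclohexanecarboxylate [2-(cyclohexanecarbonyloxy)acrolein]
Conditions: toluene, 110 °C
Reagents that add atoms: none
Why: thermal retro-hetero-Diels–Alder fragmentation of the 4H-1,3-dioxin should expel acetone and release the 2-acyloxyacrolein.

Step 3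
Reactants: 5 2-(cyclohexanecarbonyloxy)acrolein; 6 isoprene
Product: 7 (1R)-1-formyl-4-methylcyclohex-3-en-1-yl cyclohexanecarboxylate
Conditions: (R)-1,1'-binaphthyl-2,2'-diamine (5 mol %), Tf2NH (9.5 mol %), 6 (3 equiv), EtCN, −75 → −40 °C
Reagents that add atoms: none
Why: The primary ammonium salt condenses with the α-substituted enal 5 to an aldiminium ion whose LUMO is lowered and whose acyloxy carbonyl is hydrogen-bonded to the second ammonium group, so that one face of the C=C bond is shielded by the binaphthyl backbone. Isoprene then adds in a concerted, asynchronous [4+2] cycloaddition (suprafacial on both partners) that closes the six-membered carbocycle through the new C5–C6 and C1–C2 bonds; the closest known reaction type is the organoammonium-catalysed enantioselective Diels–Alder reaction of α-acyloxyacroleins with dienes. The only new stereocentre, C1, is under catalyst control. The step needs "para" regioselectivity, which the substrate secures because the larger HOMO coefficient of isoprene (the CH2 next to the methyl-bearing carbon) bonds to the β-carbon of the iminium ion and so places the methyl-bearing carbon 1,4 to the acyloxy carbon. Hydrolysis of the product iminium ion should release aldehyde 7 and the catalyst.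

Step 4
Reactants: 7 (1R)-1-formyl-4-methylcyclohex-3-en-1-yl cyclohexanecarboxylate
Product: 8 (1R)-1-(1-hydroxyethyl)-4-methylcyclohex-3-en-1-ol (both carbinol epimers)
Conditions: MeMgBr (4 equiv), THF, −78 → 23 °C; aq. NH4Cl
Reagents that add atoms: methylmagnesium bromide, C[Mg]Br
Why: Grignard addition to the aldehyde and, with excess reagent, double addition to the ester (after 1,2-acyl shift to the new alkoxide) should free the tertiary alcohol; the new carbinol centre is uncontrolled but is destroyed in the next step.

Step 5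
Reactants: 8 (1R)-1-(1-hydroxyethyl)-4-methylcyclohex-3-en-1-ol
Product: 9 1-[(1R)-1-hydroxy-4-methylcyclohex-3-en-1-yl]ethan-1-one
Conditions: IBX, DMSO, 23 °C
Reagents that add atoms: none
Why: IBX oxidation of the secondary alcohol of a 1,2-diol should give the α-hydroxy ketone without glycol cleavage, the tertiary alcohol and the alkene being inert.

Step 6
Reactants: 9 1-[(1R)-1-hydroxy-4-methylcyclohex-3-en-1-yl]ethan-1-one
Product: 10 1-[(1R,3S,4S)-3-chloro-4-methyl-7-oxabicyclo[2.2.1]heptan-1-yl]ethan-1-one
Conditions: NCS (1.1 equiv), (CF3)2CHOH–CH2Cl2 (1:4), −20 °C, dark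
Reagents that add atoms: N-chlorosuccinimide, O=C1CCC(=O)N1Cl
Why: in this intramolecular chloroetherification (halocyclisation) the C1 hydroxyl can reach the Markovnikov terminus C4 only on its own face while chlorine is delivered anti to C3, so that C3–Cl (trans) and C4–O (cis to the C1 oxygen) should be fixed in one event by 5-exo closure through a boat.

Step 7
Reactants: 10 1-[(1R,3S,4S)-3-chloro-4-methyl-7-oxabicyclo[2.2.1]heptan-1-yl]ethan-1-one
Product: 11 1-[(1R,3S,4S)-4-bromo-3-chloro-4-methyl-1-(trimethylsilyloxy)cyclohexyl]ethan-1-one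
Conditions: Me3SiBr (2 equiv), CH2Cl2, −40 → 0 °C; cold aq. NaHCO3
Reagents that add atoms: bromotrimethylsilane, C[Si](C)(C)Br
Why: in this silyl-halide cleavage of a strained bridged ether, O-silylation is followed by ionisation of the tertiary C4–O bond (the C1–O bond is held by the destabilising α-acetyl group) with assistance from the antiperiplanar endo C3 chlorine, and anti opening of the chloronium-like ion at its tertiary carbon by bromide, the same anti capture that governs chlorine addition to trisubstituted alkenes, should install C4–Br with retention and leave C1–O as its trimethylsilyl ether.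

Step 8
Reactants: 11 1-[(1R,3S,4S)-4-bromo-3-chloro-4-methyl-1-(trimethylsilyloxy)cyclohexyl]ethan-1-one; 12 3-methylbut-2-enal
Product: 14 (3S)-1-[(1R,3S,4S)-4-bromo-3-chloro-4-methyl-1-(trimethylsilyloxy)cyclohexyl]-3-hydroxy-5-methylhex-4-en-1-one, via boron enolate 13 (not isolated)
Conditions: (+)-Ipc2BCl (1.5 equiv), Et3N, Et2O, 0 °C; then 12, −78 → −25 °C; pH 7 buffer, MeOH, 30% H2O2, 0 °C
Reagents that add atoms: none
Why: in this diisopinocampheylboron-mediated aldol addition of a methyl ketone, soft enolisation can occur only at the methyl group (C1 is quaternary) and spares the tertiary bromide, and the chiral boron enolate should add 1,2 to the enal with reagent-controlled facial selectivity to set the (S)-carbinol.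

Step 9
Reactants: 14 the (3S)-β-hydroxy ketone
Product: 15 (3S)-1-[(1R,3S,4S)-4-bromo-3-chloro-4-methyl-1-(trimethylsilyloxy)cyclohexyl]-5-methyl-3-(triethylsilyloxy)hex-4-en-1-one
Conditions: Et3SiOTf (1.3 equiv), 2,6-lutidine, CH2Cl2, −78 °C
Reagents that add atoms: triethylsilyl trifluoromethanesulfonate, CC[Si](CC)(CC)OS(=O)(=O)C(F)(F)F
Why: silyl triflate silylation of the secondary allylic alcohol with a hindered base should block retro-aldol cleavage and titanium alkoxide formation in the next step.

Step 10
Reactants: 15 the β-triethylsilyloxy ketone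
Product: 16 triethyl{[(4S)-2-[(1R,3S,4S)-4-bromo-3-chloro-4-methyl-1-(trimethylsilyloxy)cyclohexyl]-6-methylhepta-1,5-dien-4-yl]oxy}silane
Conditions: Cp2TiMe2 (3 equiv), toluene–THF, 65 °C, dark
Reagents that add atoms: dimethyltitanocene, C[Ti](C)(C1C=CC=C1)C1C=CC=C1
Why: Petasis methylenation with a non-basic titanium methylidene should convert the hindered, enolisable β-silyloxy ketone into the 1,1-disubstituted alkene without β-elimination or attack on the alkyl halides.

Step 11
Reactants: 16 the bis-silyl ether
Product: 17 (1R,3S,4S)-4-bromo-3-chloro-1-[(4S)-4-hydroxy-6-methylhepta-1,5-dien-2-yl]-4-methylcyclohexan-1-ol (target)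
Conditions: Bu4NF–AcOH (1:1, 3 equiv), THF, 0 → 23 °C
Reagents that add atoms: none
Why: buffered fluoride desilylation (Si–F bond formation) should cleave both silyl ethers under near-neutral conditions that spare the tertiary bromide and the acid-labile allylic alcohols.

Compound list
1 | 2,2-dimethyl-1,3-dioxan-5-one | CC1(C)OCC(=O)CO1 | starting material
2 | cyclohexanecarbonyl chloride | O=C(Cl)C1CCCCC1 | starting material
3 | potassium 2,2-dimethyl-4H-1,3-dioxin-5-olate (potassium enolate of 1) | CC1(C)OCC([O-])=CO1.[K+] | intermediate (not isolated)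
4 | 2,2-dimethyl-4H-1,3-dioxin-5-yl cyclohexanecarboxylate | CC1(C)OCC(OC(=O)C2CCCCC2)=CO1 | intermediate
5 | 3-oxoprop-1-en-2-yl cyclohexanecarboxylate [2-(cyclohexanecarbonyloxy)acrolein] | C=C(OC(=O)C1CCCCC1)C=O | intermediate
6 | isoprene (2-methylbuta-1,3-diene) | C=CC(C)=C | starting material
7 | (1R)-1-formyl-4-methylcyclohex-3-en-1-yl cyclohexanecarboxylate | O=C[C@@]1(OC(=O)C2CCCCC2)CCC(C)=CC1 | intermediate
8 | (1R)-1-(1-hydroxyethyl)-4-methylcyclohex-3-en-1-ol (both carbinol epimers) | CC(O)[C@@]1(O)CCC(C)=CC1 | intermediate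
9 | 1-[(1R)-1-hydroxy-4-methylcyclohex-3-en-1-yl]ethan-1-one | CC(=O)[C@@]1(O)CCC(C)=CC1 | intermediate
10 | 1-[(1R,3S,4S)-3-chloro-4-methyl-7-oxabicyclo[2.2.1]heptan-1-yl]ethan-1-one (chlorine anti to the oxygen bridge) | CC(=O)[C@@]1(O2)CC[C@@]2(C)[C@@H](Cl)C1 | intermediate
11 | 1-[(1R,3S,4S)-4-bromo-3-chloro-4-methyl-1-(trimethylsilyloxy)cyclohexyl]ethan-1-one | CC(=O)[C@@]1(O[Si](C)(C)C)CC[C@](C)(Br)[C@@H](Cl)C1 | intermediate
12 | 3-methylbut-2-enal | CC(C)=CC=O | starting material
13 | O-diisopinocampheylboron enolate of 11, from (+)-Ipc2BCl (boron on the enolate oxygen, terminal CH2=) | C=C(OB([C@@H]1[C@@H](C)[C@@H]2C[C@H](C1)C2(C)C)[C@@H]1[C@@H](C)[C@@H]2C[C@H](C1)C2(C)C)[C@@]1(O[Si](C)(C)C)CC[C@](C)(Br)[C@@H](Cl)C1 | intermediate (not isolated)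
14 | (3S)-1-[(1R,3S,4S)-4-bromo-3-chloro-4-methyl-1-(trimethylsilyloxy)cyclohexyl]-3-hydroxy-5-methylhex-4-en-1-one | CC(C)=C[C@@H](O)CC(=O)[C@@]1(O[Si](C)(C)C)CC[C@](C)(Br)[C@@H](Cl)C1 | intermediate
15 | (3S)-1-[(1R,3S,4S)-4-bromo-3-chloro-4-methyl-1-(trimethylsilyloxy)cyclohexyl]-5-methyl-3-(triethylsilyloxy)hex-4-en-1-one | CC(C)=C[C@@H](O[Si](CC)(CC)CC)CC(=O)[C@@]1(O[Si](C)(C)C)CC[C@](C)(Br)[C@@H](Cl)C1 | intermediate
16 | triethyl{[(4S)-2-[(1R,3S,4S)-4-bromo-3-chloro-4-methyl-1-(trimethylsilyloxy)cyclohexyl]-6-methylhepta-1,5-dien-4-yl]oxy}silane | CC(C)=C[C@@H](O[Si](CC)(CC)CC)CC(=C)[C@@]1(O[Si](C)(C)C)CC[C@](C)(Br)[C@@H](Cl)C1 | intermediate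
17 | (1R,3S,4S)-4-bromo-3-chloro-1-[(4S)-4-hydroxy-6-methylhepta-1,5-dien-2-yl]-4-methylcyclohexan-1-ol | C=C(C[C@H](O)C=C(C)C)[C@@]1(O)CC[C@](C)(Br)[C@@H](Cl)C1 | target

Total step count: 11. Longest linear sequence: 11 steps (from 1).

Steps most likely to fail

Step 7. The ionising cleavage of the bridged ether may erode the configuration at C4 (bromide entering syn to chlorine), divert into E1 elimination, or revert by reclosure of the oxygen bridge. The fallback sets out from 9 and comes back to the route at 11, so that the tertiary bromide is made on a monocyclic chair and not at a bridgehead. Hydroxyl-directed epoxidation of 9 [VO(acac)2, t-BuOOH, CH2Cl2] should give the cis-epoxy alcohol 1-[(1R,3R,6S)-3-hydroxy-6-methyl-7-oxabicyclo[4.1.0]heptan-3-yl]ethan-1-one F1. SN2 opening by chloride at the secondary epoxide carbon (LiCl, AcOH, THF), trans-diaxial in the conformer with axial acetyl, should give the chlorohydrin 1-[(1R,3S,4S)-3-chloro-1,4-dihydroxy-4-methylcyclohexyl]ethan-1-one F2. Bis-silylation (Me3SiOTf, 2,6-lutidine) should give 1-[(1R,3S,4S)-3-chloro-4-methyl-1,4-bis(trimethylsilyloxy)cyclohexyl]ethan-1-one F3. Its tertiary C4 silyl ether, with the C3 chlorine antiperiplanar, is then exchanged for bromide with Me3SiBr at low temperature (chloronium-assisted substitution with retention) to give 11.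

Step 6. Ene-type allylic chlorination of the trisubstituted alkene, or chlorine transfer to the face syn to the hydroxyl, may outrun the cross-ring capture by oxygen. The fallback sets out from 9 and comes back at 10: 9 is taken through F1 and F2 as described above, and acid-catalysed cyclodehydration of the cis-1,4-diol F2 (camphorsulfonic acid cat., CH2Cl2, 4 Å molecular sieves) should close the oxygen bridge at C4. This replaces the halocyclisation by directed epoxidation, chloride opening and etherification, and makes no further compound.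

Step 8. The facial selectivity of the chiral boron enolate towards the enal may be poor (mismatch with the C1 stereocentre), and the amine base may cause loss of HBr. The fallback sets out from 11 and comes back at 14. Soft enolisation (Me3SiOTf, Et3N, CH2Cl2, 0 °C) should give the silyl enol ether trimethyl({1-[(1R,3S,4S)-4-bromo-3-chloro-4-methyl-1-(trimethylsilyloxy)cyclohexyl]ethenyl}oxy)silane F4. A chiral-Lewis-base-catalysed Mukaiyama aldol addition to 12 (SiCl4, chiral bisphosphoramide cat., CH2Cl2, −78 °C) then forms the C–C bond under catalyst control and without base.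

Further compounds
F1 | step 7 | 1-[(1R,3R,6S)-3-hydroxy-6-methyl-7-oxabicyclo[4.1.0]heptan-3-yl]ethan-1-one | CC(=O)[C@@]1(O)CC[C@]2(C)O[C@@H]2C1
F2 | step 7 | 1-[(1R,3S,4S)-3-chloro-1,4-dihydroxy-4-methylcyclohexyl]ethan-1-one | CC(=O)[C@@]1(O)CC[C@](C)(O)[C@@H](Cl)C1
F3 | step 7 | 1-[(1R,3S,4S)-3-chloro-4-methyl-1,4-bis(trimethylsilyloxy)cyclohexyl]ethan-1-one | CC(=O)[C@@]1(O[Si](C)(C)C)CC[C@](C)(O[Si](C)(C)C)[C@@H](Cl)C1
F0 | step 6 | none | none
F4 | step 8 | trimethyl({1-[(1R,3S,4S)-4-bromo-3-chloro-4-methyl-1-(trimethylsilyloxy)cyclohexyl]ethenyl}oxy)silane | C=C(O[Si](C)(C)C)[C@@]1(O[Si](C)(C)C)CC[C@](C)(Br)[C@@H](Cl)C1
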